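Tuesday's highest reading of target was 49.0 % of the substrate charged, and Friday's was 41.7 %, so I asked what the extra substrate had cost. At 2.00 h substrate plus target read 45.6 % of the charge in Friday's run and 51.4 % in Tuesday's, so more of the charge had gone elsewhere in the run with more substrate. I therefore took the peak odds, target at its peak over the rest of the charge, and divided them by the equivalents of reagent per substrate. This ratio, κ, is a kind of selectivity factor.

all flasks: reagent 1.44 M
- Friday's: substrate 1.2 M; the very flask that is asked about, followed so far
- Tuesday's: substrate 0.80 M; run made earlier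
- flask: substrate 1.2 M; time 25 h

- Friday's (time / h: target / %, substrate / %): 0.667: 25.0, 17.9; 1.00: 33.1, 11.6; 2.00: 40.4, 5.2; 3.00: 41.7, 1.2; 6.00: 39.4, 0.1; 10.0: 37.5, 1.2
- Tuesday's (time / h: target / %, substrate / %): 0.667: 25.9, 24.7; 1.00: 37.7, 14.9; 2.00: 47.5, 3.9; 3.00: 49.0, 1.3; 6.00: 46.2, 0; 10.0: 44.0, 1.8

(standard deviation of a reading: 1 percentage point)



1. when, up to 25 h, the flask holds most target
2. the amount of target, in percent of the substrate charged, at that time

Tuesday's readings gave κ = 0.534. Turning the substrate up to 1.2 M by hand at that κ gave a peak of 39.0 %, and Friday's flask read 41.7 %, which is κ = 0.596. I carried the mean, κ = 0.565, the peak odds per equivalent of reagent, and it gave me 40.4 % for this flask.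

Turning the time up promised little by hand. In Friday's flask substrate read 1.2 % at 3.00 h, and target had fallen to 37.5 % by 10.0 h, so I looked for the peak near 3.00 h, not at the end.

The forecast gave a peak of 42 % at 3.3 h, more target than my 40.4 %, holding that “the maximum should be early, not at 25 h”.

The flask peaked at 2.46 h with 41.3 %, when homo dimer held 45.4 % of the substrate charged, two substrate counted in each homo dimer. Put as κ, that peak is 0.587.

    substrate + reagent → intermediate + released group (k = 1.10 L mol⁻¹ h⁻¹)
    intermediate → target (k = 2.80 h⁻¹)
    target ⇌ isomer of the product (K = 0.460, k = 0.180 h⁻¹)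
    2 substrate → homo dimer (k = 1.10 L mol⁻¹ h⁻¹)

For the neighbour, this flask with 0.36 M of reagent, the carried κ = 0.565 gave odds of 0.169, so a peak of 14.5 %. The computed flask gives 15.6 %.

The numbers in the tables were computed for substances that don't exist; the scatter is artificial.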